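**Plan**

- Retrosynthetic cuts: the C1–CH3 bond of the cyclohexene (alkenyl triflate + methyl); the choice of ring arm that holds the C1=C2 olefin (back to a Cs-symmetric 4,4-disubstituted cyclohexanone); the tertiary C4–O ester bond together with the ring's saturation (back to 4-isopropylphenol and the free benzoic acid); the two aryl–prenyl bonds.
- Forward order: the acid is made by double Stille prenylation and saponification. No ring is ever closed: the carbocycle is the benzene ring of 4-isopropylphenol, dearomatized by iodine(III) with the acid as the nucleophile at the para carbon. The dienone is then reduced to the symmetric ketone, desymmetrized as its enol triflate and methylated.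
- Enabling feature: in the six-membered carbocycle the carbon bearing O and isopropyl (C4) is para to the carbon bearing methyl (C1), and its two ring arms (C3–C2 and C5–C6) differ only in which one holds the C1=C2 double bond. The ring is therefore a 4-alkylphenol in disguise, and C4 is only a prochiral centre until the olefin is placed.
- Stereochemistry: the single stereocentre C4 (R) is set in step 5 by reagent control. A C2-symmetric chiral lithium amide removes one enantiotopic α-proton of the ketone and so fixes the olefin in the pro-R arm. The methylation does not touch C4.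
- Gain: the hindered tertiary ester bond is made by cation–carboxylate combination on a flat ring, not by acylating a tertiary alcohol.

Key step: step 3

Assumption: the sense of enantiotopic proton selection by the lithium amide of (R,R)-bis(1-phenylethyl)amine is taken as that established for 4-tert-butylcyclohexanone, which with isopropyl equatorial and the ester axial maps onto removal of the α-proton of the pro-R arm; if the sense proved opposite, the equally available (S,S)-amine would be used with no other change.

**Route**

Step 1
Reactants: 1 methyl 3,5-dibromo-4-methoxybenzoate; 2 tributyl(3-methylbut-2-en-1-yl)stannane (2.4 equiv)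
Product: 4 methyl 4-methoxy-3,5-bis(3-methylbut-2-en-1-yl)benzoate, via mono-prenylated bromide 3 (not isolated)
Conditions: Pd(PPh3)4 (5 mol %), DMF, 100 °C
Reagents that add atoms: none
Why: Twofold Stille cross-coupling, in which both ester-activated aryl C–Br bonds undergo oxidative addition and the prenyl group should be delivered through its unsubstituted terminus (reductive elimination at the less hindered end of the prenyl–palladium unit) to give the linear 3-methylbut-2-enyl arene twice; no stereocentre is formed.

Step 2
Reactants: 4 methyl 4-methoxy-3,5-bis(3-methylbut-2-en-1-yl)benzoate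
Product: 5 4-methoxy-3,5-bis(3-methylbut-2-en-1-yl)benzoic acid
Conditions: LiOH·H2O, THF/MeOH/H2O, 50 °C; then 1 M HCl, 0 °C
Reagents that add atoms: lithium hydroxide, [Li+].[OH-]
Why: Saponification of an unhindered methyl benzoate, to which the prenyl olefins and the aryl methyl ether are inert, with cold dilute acidification so that the trisubstituted olefins are not hydrated.

Step 3
Reactants: 5 4-methoxy-3,5-bis(3-methylbut-2-en-1-yl)benzoic acid (2.1 equiv); 6 (diacetoxyiodo)benzene; 7 4-(propan-2-yl)phenol
Product: 10 4-oxo-1-(propan-2-yl)cyclohexa-2,5-dien-1-yl 4-methoxy-3,5-bis(3-methylbut-2-en-1-yl)benzoate, via bis(aroyloxy)iodobenzene 8 (not isolated), via aryloxy(aroyloxy)iodane 9 (not isolated)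
Conditions: 5, 6, PhCl, 50 °C, 20 mbar (AcOH distilled off); then 7, CH2Cl2, 0 °C
Reagents that add atoms: none
Why: Ligand exchange first converts 6 and two molecules of 5 into the bis(aroyloxy)-λ3-iodane 8 (removal of acetic acid drives the equilibrium), phenol 7 then displaces one carboxylate at iodine to give 9, and reductive departure of iodobenzene makes the isopropyl-bearing para carbon electrophilic, so that the carboxylate of 5, the only nucleophile present, bonds to it and leaves the ring as a cross-conjugated 2,5-dienone. The closest known reaction type is the iodine(III)-mediated oxidative dearomatization of 4-alkylphenols in carboxylic acid media to 4-acyloxy-4-alkylcyclohexa-2,5-dienones (p-quinol esters). No ring is closed: the carbocycle of the target is the benzene ring of 7, whose aromaticity is traded for the tertiary C–O ester bond. No stereocentre is created, because C4 of 10 lies on a mirror plane (O and isopropyl in the plane, two identical enone arms), so the configuration is deferred to step 5 and nothing can be scrambled here. The step needs para rather than ortho capture, which iodine(III) oxidants generally give with 4-alkylphenols because the alkyl group best stabilises positive charge at the para carbon. It also needs oxidation of the phenol in preference to the prenyl olefins, which the fast O–I ligand exchange of a phenol should secure since unactivated olefins react with such iodanes only under Lewis acid activation, and low temperature without strong acid should hold back loss of the isopropyl methine proton to a quinone methide.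

Step 4
Reactants: 10 4-oxo-1-(propan-2-yl)cyclohexa-2,5-dien-1-yl 4-methoxy-3,5-bis(3-methylbut-2-en-1-yl)benzoate
Product: 12 4-oxo-1-(propan-2-yl)cyclohexyl 4-methoxy-3,5-bis(3-methylbut-2-en-1-yl)benzoate, via racemic enone 11 (not isolated)
Conditions: [(Ph3P)CuH]6 (0.8 equiv), H2O (20 equiv), degassed PhMe, rt
Reagents that add atoms: none
Why: Stryker conjugate reduction, in which copper(I) hydride delivers hydride only to the β-carbons of the two enone units (isolated trisubstituted olefins and the benzoate are inert) and water protonates each copper enolate so that enone 11 is reduced in turn; the hydridic, non-electron-transfer pathway should avoid reductive loss of the γ-aroyloxy group and re-aromatization, and the product is achiral.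

Step 5
Reactants: 12 4-oxo-1-(propan-2-yl)cyclohexyl 4-methoxy-3,5-bis(3-methylbut-2-en-1-yl)benzoate
Product: 14 (1R)-1-(propan-2-yl)-4-[(trifluoromethanesulfonyl)oxy]cyclohex-3-en-1-yl 4-methoxy-3,5-bis(3-methylbut-2-en-1-yl)benzoate, via lithium enolate 13 (not isolated)
Conditions: (R,R)-bis(1-phenylethyl)amine·HCl, n-BuLi (2 equiv), THF, −78 °C (amide + LiCl); 12, −78 °C; then Comins' reagent, −78 to 0 °C
Reagents that add atoms: lithium (R,R)-bis(1-phenylethyl)amide, C[C@@H](N([Li])[C@H](C)c1ccccc1)c1ccccc1 (lithium of 13); Comins' reagent, O=S(=O)(N(c1ccc(Cl)cn1)S(=O)(=O)C(F)(F)F)C(F)(F)F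
Why: Enantioselective deprotonation of a prochiral 4,4-disubstituted cyclohexanone by a chiral lithium amide (LiCl-assisted external quench) followed by O-triflation of the enolate, in which the chair with isopropyl equatorial and the ester axial presents two enantiotopic axial α-protons and the C2-symmetric amide should remove that of the pro-R CH2CH2C(=O) arm, placing the enol double bond in that arm and making C4 (R); the non-enolizable, hindered benzoate should not be attacked by the bulky amide at −78 °C.

Step 6
Reactants: 14 (1R)-1-(propan-2-yl)-4-[(trifluoromethanesulfonyl)oxy]cyclohex-3-en-1-yl 4-methoxy-3,5-bis(3-methylbut-2-en-1-yl)benzoate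
Product: 15 (1R)-4-methyl-1-(propan-2-yl)cyclohex-3-en-1-yl 4-methoxy-3,5-bis(3-methylbut-2-en-1-yl)benzoate
Conditions: MeMgBr (1.5 equiv), Fe(acac)3 (5 mol %), THF/NMP, −30 °C
Reagents that add atoms: methylmagnesium bromide, C[Mg]Br
Why: Iron-catalysed Kumada-type cross-coupling of an alkenyl triflate with a methyl Grignard reagent, which should be faster at −30 °C than addition to the hindered benzoate and replaces OTf by CH3 without moving the double bond, so the C4 stereocentre, which takes no part, stays (R).

**Compound list**

1 | methyl 3,5-dibromo-4-methoxybenzoate | COC(=O)c1cc(Br)c(OC)c(Br)c1 | starting material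
2 | tributyl(3-methylbut-2-en-1-yl)stannane | CCCC[Sn](CCCC)(CCCC)CC=C(C)C | starting material
3 | methyl 3-bromo-4-methoxy-5-(3-methylbut-2-en-1-yl)benzoate | COC(=O)c1cc(Br)c(OC)c(CC=C(C)C)c1 | intermediate (not isolated)
4 | methyl 4-methoxy-3,5-bis(3-methylbut-2-en-1-yl)benzoate | COC(=O)c1cc(CC=C(C)C)c(OC)c(CC=C(C)C)c1 | intermediate
5 | 4-methoxy-3,5-bis(3-methylbut-2-en-1-yl)benzoic acid | COc1c(CC=C(C)C)cc(C(=O)O)cc1CC=C(C)C | intermediate
6 | (diacetoxyiodo)benzene | CC(=O)OI(OC(C)=O)c1ccccc1 | starting material
7 | 4-(propan-2-yl)phenol | CC(C)c1ccc(O)cc1 | starting material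
8 | phenyl-λ3-iodanediyl bis[4-methoxy-3,5-bis(3-methylbut-2-en-1-yl)benzoate] | COc1c(CC=C(C)C)cc(C(=O)OI(OC(=O)c2cc(CC=C(C)C)c(OC)c(CC=C(C)C)c2)c2ccccc2)cc1CC=C(C)C | intermediate (not isolated)
9 | phenyl[4-(propan-2-yl)phenoxy]-λ3-iodanyl 4-methoxy-3,5-bis(3-methylbut-2-en-1-yl)benzoate | COc1c(CC=C(C)C)cc(C(=O)OI(Oc2ccc(C(C)C)cc2)c2ccccc2)cc1CC=C(C)C | intermediate (not isolated)
10 | 4-oxo-1-(propan-2-yl)cyclohexa-2,5-dien-1-yl 4-methoxy-3,5-bis(3-methylbut-2-en-1-yl)benzoate | COc1c(CC=C(C)C)cc(C(=O)OC2(C(C)C)C=CC(=O)C=C2)cc1CC=C(C)C | intermediate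
11 | 4-oxo-1-(propan-2-yl)cyclohex-2-en-1-yl 4-methoxy-3,5-bis(3-methylbut-2-en-1-yl)benzoate (racemic) | COc1c(CC=C(C)C)cc(C(=O)OC2(C(C)C)C=CC(=O)CC2)cc1CC=C(C)C | intermediate (not isolated)
12 | 4-oxo-1-(propan-2-yl)cyclohexyl 4-methoxy-3,5-bis(3-methylbut-2-en-1-yl)benzoate | COc1c(CC=C(C)C)cc(C(=O)OC2(C(C)C)CCC(=O)CC2)cc1CC=C(C)C | intermediate
13 | lithium (4R)-4-{[4-methoxy-3,5-bis(3-methylbut-2-en-1-yl)benzoyl]oxy}-4-(propan-2-yl)cyclohex-1-en-1-olate | COc1c(CC=C(C)C)cc(C(=O)O[C@@]2(C(C)C)CC=C(O[Li])CC2)cc1CC=C(C)C | intermediate (not isolated)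
14 | (1R)-1-(propan-2-yl)-4-[(trifluoromethanesulfonyl)oxy]cyclohex-3-en-1-yl 4-methoxy-3,5-bis(3-methylbut-2-en-1-yl)benzoate | COc1c(CC=C(C)C)cc(C(=O)O[C@@]2(C(C)C)CC=C(OS(=O)(=O)C(F)(F)F)CC2)cc1CC=C(C)C | intermediate
15 | (1R)-4-methyl-1-(propan-2-yl)cyclohex-3-en-1-yl 4-methoxy-3,5-bis(3-methylbut-2-en-1-yl)benzoate | COc1c(CC=C(C)C)cc(C(=O)O[C@@]2(C(C)C)CC=C(C)CC2)cc1CC=C(C)C | target

**Step count and risks**

Total step count: 6. Longest linear sequence: 6 steps (1 to 15); phenol 7 enters at step 3.

Steps most likely to fail:

Step 3. The cationic intermediate may lose the isopropyl methine proton to a quinone methide, which would add the acid at the benzylic carbon and return an aromatic compound. Capture may also occur at the ortho carbon, and the iodane may attack the prenyl olefins. Fallback, from 7 back to 10: the oxygen is introduced without a cation and the ester bond is made by acylation of the less hindered quinol. Phenol 7 is treated with Oxone and NaHCO3 in aqueous MeCN (singlet-oxygen dearomatization) to give 4-hydroperoxy-4-(propan-2-yl)cyclohexa-2,5-dien-1-one F1, which dimethyl sulfide reduces to 4-hydroxy-4-(propan-2-yl)cyclohexa-2,5-dien-1-one F2. Acid 5 is dehydrated with DCC (0.5 equiv) in CH2Cl2 to 4-methoxy-3,5-bis(3-methylbut-2-en-1-yl)benzoic anhydride F3. F2 is then acylated with F3 (Et3N, DMAP, CH2Cl2), and the route is rejoined at 10.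

Step 5. Discrimination between the enantiotopic α-protons may be poor, because a minor chair with axial isopropyl reacts with the opposite sense or the axial ester perturbs the usual transition state. The enolate carbon may also take the aroyl group from the syn-axial oxygen before it is triflated. Fallback, from 5 directly to 15: the stereocentre is drawn from the chiral pool and no enolate is involved. Acid 5 is converted with 1-chloro-N,N,2-trimethylprop-1-en-1-amine (Ghosez's reagent) in CH2Cl2 to 4-methoxy-3,5-bis(3-methylbut-2-en-1-yl)benzoyl chloride F4. Purchased (R)-(−)-terpinen-4-ol F5 is deprotonated with n-BuLi in THF at −78 °C to lithium (R)-terpinen-4-olate F6, which is acylated by F4 to give 15.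

Step 4. The second conjugate reduction may stall at the enone, or electron transfer may expel the γ-carboxylate and re-aromatize the ring. Fallback, from 10 back to 14, bypassing 12: the two olefins are reduced one at a time, and the first reduction sets the stereocentre. Dienone 10 is desymmetrized with an ene-reductase of the Old Yellow Enzyme family (member chosen from a panel, NADPH recycled with glucose dehydrogenase and glucose, buffer with cosolvent, 30 °C) to (1S)-4-oxo-1-(propan-2-yl)cyclohex-2-en-1-yl 4-methoxy-3,5-bis(3-methylbut-2-en-1-yl)benzoate F7. Conjugate reduction of F7 with L-Selectride (THF, −78 °C) generates enolate 13 regiospecifically in the former enone arm, and Comins' reagent traps it as 14.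

**Further compounds**

F1 | step 3 | 4-hydroperoxy-4-(propan-2-yl)cyclohexa-2,5-dien-1-one | CC(C)C1(OO)C=CC(=O)C=C1
F2 | step 3 | 4-hydroxy-4-(propan-2-yl)cyclohexa-2,5-dien-1-one | CC(C)C1(O)C=CC(=O)C=C1
F3 | step 3 | 4-methoxy-3,5-bis(3-methylbut-2-en-1-yl)benzoic anhydride | COc1c(CC=C(C)C)cc(C(=O)OC(=O)c2cc(CC=C(C)C)c(OC)c(CC=C(C)C)c2)cc1CC=C(C)C
F4 | step 5 | 4-methoxy-3,5-bis(3-methylbut-2-en-1-yl)benzoyl chloride | COc1c(CC=C(C)C)cc(C(Cl)=O)cc1CC=C(C)C
F5 | step 5 | (R)-(−)-terpinen-4-ol, (1R)-4-methyl-1-(propan-2-yl)cyclohex-3-en-1-ol (purchased) | CC1=CC[C@@](O)(C(C)C)CC1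
F6 | step 5 | lithium (R)-terpinen-4-olate, lithium (1R)-4-methyl-1-(propan-2-yl)cyclohex-3-en-1-olate | CC1=CC[C@@](O[Li])(C(C)C)CC1
F7 | step 4 | (1S)-4-oxo-1-(propan-2-yl)cyclohex-2-en-1-yl 4-methoxy-3,5-bis(3-methylbut-2-en-1-yl)benzoate | COc1c(CC=C(C)C)cc(C(=O)O[C@@]2(C(C)C)C=CC(=O)CC2)cc1CC=C(C)C
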